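Ring A of the 6-methylflavone half is formed last, from open-chain pieces, on a finished 4-pyranone (ring C). The key step exploits the contiguous C5–OH, C6–CH3, C7–OCH3 triad beside the C4a–C8a fusion. A pyranylketene, released from a diazomethyl ketone by Wolff shift, adds 1-methoxypropyne and rearranges through a cyclobutenone to the phenol. This forges C8–C8a, C5–C6, C7–C8 and C4a–C5 in one operation with fixed regiochemistry. The precursor is the diazoketone of a 6-aryl-4-oxo-4H-pyran-2-carboxylic acid whose aryl group already carries the tri-O-benzyl apigenin half through the C3'–C8'' biaryl bond. It is assembled convergently by Suzuki coupling, and hydrogenolysis ends the route.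

Key step: step 11

Remarks on the chemistry:
- Locants: unit 1 is the 6-methylflavone half (its ring B primed); unit 2 is the apigenin half (double-primed, its ring B triple-primed).
- The C3'–C8'' axis is not a defined stereoelement in the target and is treated as freely rotating.
- 1-Methoxypropyne is assumed not to be purchasable and is made in step 10.
- The pyranone acid is built on the simple bromoarene before the biaryl coupling, so the flavone of unit 2 never meets Claisen bases.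

Step 1
Reactants: 1 apigenin
Product: 2 5,7,4'-tri-O-benzylapigenin
Conditions: BnBr (4.5 equiv), K2CO3, n-Bu4NI (cat.), DMF, 80 °C
Reagents that add atoms: benzyl bromide, BrCc1ccccc1
Why: Williamson ether synthesis; excess benzyl bromide in hot DMF should also alkylate the hydrogen-bonded 5-hydroxyl, which must be capped so that the next step is directed to C8.

Step 2
Reactants: 2 5,7,4'-tri-O-benzylapigenin
Product: 3 8-iodo-5,7,4'-tri-O-benzylapigenin
Conditions: NIS (1.1 equiv), TFA (cat.), MeCN/CH2Cl2, 0 °C to rt, dark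
Reagents that add atoms: N-iodosuccinimide, O=C1CCC(=O)N1I
Why: Electrophilic aromatic iodination; in fully O-alkylated 5,7-dioxygenated flavones ring A is the most electron-rich ring and C8 (between one benzyloxy group and the ring oxygen) is more accessible than C6 (between two benzyloxy groups), which is the known site preference of this class.

Step 3
Reactants: 4 1-(3-bromo-4-hydroxyphenyl)ethanone
Product: 5 1-[4-(benzyloxy)-3-bromophenyl]ethanone
Conditions: BnBr, K2CO3, acetone, reflux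
Reagents that add atoms: benzyl bromide, BrCc1ccccc1
Why: Williamson ether synthesis of an acidic para-acyl phenol under mild carbonate conditions.

Step 4
Reactants: 5 1-[4-(benzyloxy)-3-bromophenyl]ethanone
Product: 6 1-[4-(benzyloxy)-3-bromophenyl]butane-1,3-dione
Conditions: NaH (2.5 equiv), EtOAc (4 equiv), THF, 0 °C to reflux; then aq. HCl
Reagents that add atoms: ethyl acetate, CCOC(C)=O
Why: Crossed Claisen condensation of the methyl ketone enolate with ethyl acetate, driven by irreversible deprotonation of the 1,3-diketone that forms.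

Step 5
Reactants: 6 1-[4-(benzyloxy)-3-bromophenyl]butane-1,3-dione; 7 diethyl oxalate
Product: 9 ethyl 6-[4-(benzyloxy)-3-bromophenyl]-4-oxo-4H-pyran-2-carboxylate, via triketo ester 8 (not isolated)
Conditions: NaOEt (2.2 equiv), EtOH, 0 °C to 50 °C; then HCl/EtOH, 60 °C
Reagents that add atoms: none
Why: Claisen condensation of the diketone at its terminal methyl group with diethyl oxalate (the chelidonic acid manifold), followed by acid-catalysed cyclodehydration of the 1,3,5-triketone, which can close only to the 4-pyranone with the aryl group at C6 and the ester at C2.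

Step 6
Reactants: 9 ethyl 6-[4-(benzyloxy)-3-bromophenyl]-4-oxo-4H-pyran-2-carboxylate
Product: 10 ethyl 6-[4-(benzyloxy)-3-(4,4,5,5-tetramethyl-1,3,2-dioxaborolan-2-yl)phenyl]-4-oxo-4H-pyran-2-carboxylate
Conditions: B2pin2, PdCl2(dppf) (cat.), KOAc, 1,4-dioxane, 90 °C
Reagents that add atoms: bis(pinacolato)diboron, CC1(C)OB(OC1(C)C)B1OC(C)(C)C(C)(C)O1
Why: Miyaura borylation of an aryl bromide; acetate is too weak a base to attack the pyranone or the ester.

Step 7
Reactants: 3 8-iodo-5,7,4'-tri-O-benzylapigenin; 10 ethyl 6-[4-(benzyloxy)-3-(4,4,5,5-tetramethyl-1,3,2-dioxaborolan-2-yl)phenyl]-4-oxo-4H-pyran-2-carboxylate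
Product: 11 ethyl 6-{4-(benzyloxy)-3-[5,7-bis(benzyloxy)-2-(4-(benzyloxy)phenyl)-4-oxo-4H-chromen-8-yl]phenyl}-4-oxo-4H-pyran-2-carboxylate
Conditions: Pd(OAc)2 (5 mol%), SPhos (10 mol%), CsF (3 equiv), 1,4-dioxane, 90 °C
Reagents that add atoms: none
Why: Suzuki–Miyaura coupling; the bulky electron-rich SPhos ligand suits the tri-ortho-substituted C3'–C8'' biaryl, and anhydrous fluoride activation should keep the ethyl ester and both pyranone rings intact.

Step 8
Reactants: 11 ethyl 6-{4-(benzyloxy)-3-[5,7-bis(benzyloxy)-2-(4-(benzyloxy)phenyl)-4-oxo-4H-chromen-8-yl]phenyl}-4-oxo-4H-pyran-2-carboxylate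
Product: 12 6-{4-(benzyloxy)-3-[5,7-bis(benzyloxy)-2-(4-(benzyloxy)phenyl)-4-oxo-4H-chromen-8-yl]phenyl}-4-oxo-4H-pyran-2-carboxylic acid
Conditions: Me3SnOH (4 equiv), ClCH2CH2Cl, 75 °C; then 1 M aq. HCl wash
Reagents that add atoms: trimethyltin hydroxide, C[Sn](C)(C)O
Why: Ester hydrolysis with trimethyltin hydroxide, a neutral method that avoids free hydroxide, which could open the pyranone or the flavone by conjugate addition.

Step 9
Reactants: 12 6-{4-(benzyloxy)-3-[5,7-bis(benzyloxy)-2-(4-(benzyloxy)phenyl)-4-oxo-4H-chromen-8-yl]phenyl}-4-oxo-4H-pyran-2-carboxylic acid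
Product: 14 2-diazo-1-(6-{4-(benzyloxy)-3-[5,7-bis(benzyloxy)-2-(4-(benzyloxy)phenyl)-4-oxo-4H-chromen-8-yl]phenyl}-4-oxo-4H-pyran-2-yl)ethan-1-one, via acid chloride 13 (not isolated)
Conditions: Me2C=C(Cl)NMe2 (1.2 equiv), CH2Cl2, 0 °C to rt; then CH2N2 (3 equiv), Et2O/THF, 0 °C
Reagents that add atoms: diazomethane, C=[N+]=[N-]
Why: Neutral acid chloride formation with the Ghosez chloroenamine and acylation of diazomethane (first stage of the Arndt–Eistert sequence); the excess diazomethane consumes the HCl that would otherwise give the chloromethyl ketone.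

Step 10
Reactants: 15 2-chloro-1,1-dimethoxyethane (chloroacetaldehyde dimethyl acetal)
Product: 17 1-methoxypropyne, via sodium methoxyacetylide 16 (not isolated)
Conditions: NaNH2 (3 equiv), liquid NH3, −33 °C; then MeI, −33 °C; H2O, pentane extraction, fractional distillation
Reagents that add atoms: iodomethane, CI
Why: Twofold amide-induced elimination (methanol, then HCl) gives the methoxyacetylide, whose C-alkylation by iodomethane is the standard entry to 1-alkoxyalk-1-ynes.

Step 11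
Reactants: 14 2-diazo-1-(6-{4-(benzyloxy)-3-[5,7-bis(benzyloxy)-2-(4-(benzyloxy)phenyl)-4-oxo-4H-chromen-8-yl]phenyl}-4-oxo-4H-pyran-2-yl)ethan-1-one; 17 1-methoxypropyne (4 equiv)
Product: 21 2-{4-(benzyloxy)-3-[5,7-bis(benzyloxy)-2-(4-(benzyloxy)phenyl)-4-oxo-4H-chromen-8-yl]phenyl}-5-hydroxy-7-methoxy-6-methyl-4H-chromen-4-one, via pyranylketene 18 (not isolated), via cyclobutenone 19 (not isolated), via dienylketene 20 (not isolated)
Conditions: ClCH2CH2Cl (degassed), 440 nm LED, rt; then 85 °C, sealed tube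
Reagents that add atoms: none
Why: Proposed new method: blue light should excite only the long-wavelength band of diazoketone 14 (the benzylated flavone and the pyranone absorb at shorter wavelength), N2 leaves and the pyranyl group shifts to the carbene carbon (Wolff rearrangement) to give ketene 18, whose carbonyl carbon is attacked by the methyl-bearing carbon of ynol ether 17 in a [2+2] cycloaddition that gives cyclobutenone 19. On warming, 19 should open reversibly in a conrotatory four-electron electrocyclic step to dienylketene 20, and ring A is then closed by a thermal disrotatory six-electron electrocyclisation in which the ketene carbon bonds to the pyranone CH next to the side chain (C4a–C5), followed by enolisation of the 4a-H dienone to the C5 phenol. The closest known reaction type is the diazoketone (photo-Wolff) variant of the Danheiser benzannulation, established for aryl, heteroaryl and alkenyl diazomethyl ketones with alkoxyalkynes, whereas a 4-pyranone C=C as the terminus of the final closure has not been shown. No stereocentre remains in the product, because C4 of 19 and C4a of the dienone both return to sp2. The step needs regioselectivity in the [2+2] event, secured by the polarisation of the ynol ether (CH3 ends at C6 beside the new hydroxyl, OCH3 at C7), and site selectivity in the closure, secured because only the pyranone carbon adjacent to the side chain is within reach. The closure should cost little because the pyranone C=C is only weakly aromatic and the 4a-H of the dienone lies between two carbonyl groups.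

Step 12
Reactants: 21 2-{4-(benzyloxy)-3-[5,7-bis(benzyloxy)-2-(4-(benzyloxy)phenyl)-4-oxo-4H-chromen-8-yl]phenyl}-5-hydroxy-7-methoxy-6-methyl-4H-chromen-4-one
Product: 22 8-[2-hydroxy-5-(5-hydroxy-7-methoxy-6-methyl-4-oxo-4H-chromen-2-yl)phenyl]-5,7-dihydroxy-2-(4-hydroxyphenyl)-4H-chromen-4-one (CNP0113589.0)
Conditions: H2 (1 atm), 10% Pd/C, THF/MeOH, rt
Reagents that add atoms: none
Why: Hydrogenolysis of benzyl aryl ethers over palladium on carbon; the pyranone C2=C3 bonds of both flavone units and the aryl methyl ether are not expected to be reduced at 1 atm and room temperature.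

Compound list
1 | apigenin | O=c1cc(-c2ccc(O)cc2)oc2cc(O)cc(O)c12 | starting material
2 | 5,7,4'-tri-O-benzylapigenin | O=c1cc(-c2ccc(OCc3ccccc3)cc2)oc2cc(OCc3ccccc3)cc(OCc3ccccc3)c12 | intermediate
3 | 8-iodo-5,7,4'-tri-O-benzylapigenin | O=c1cc(-c2ccc(OCc3ccccc3)cc2)oc2c(I)c(OCc3ccccc3)cc(OCc3ccccc3)c12 | intermediate
4 | 1-(3-bromo-4-hydroxyphenyl)ethanone | CC(=O)c1ccc(O)c(Br)c1 | starting material
5 | 1-[4-(benzyloxy)-3-bromophenyl]ethanone | CC(=O)c1ccc(OCc2ccccc2)c(Br)c1 | intermediate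
6 | 1-[4-(benzyloxy)-3-bromophenyl]butane-1,3-dione | CC(=O)CC(=O)c1ccc(OCc2ccccc2)c(Br)c1 | intermediate
7 | diethyl oxalate | CCOC(=O)C(=O)OCC | starting material
8 | ethyl 6-[4-(benzyloxy)-3-bromophenyl]-2,4,6-trioxohexanoate (not isolated) | CCOC(=O)C(=O)CC(=O)CC(=O)c1ccc(OCc2ccccc2)c(Br)c1 | intermediate
9 | ethyl 6-[4-(benzyloxy)-3-bromophenyl]-4-oxo-4H-pyran-2-carboxylate | CCOC(=O)c1cc(=O)cc(-c2ccc(OCc3ccccc3)c(Br)c2)o1 | intermediate
10 | ethyl 6-[4-(benzyloxy)-3-(4,4,5,5-tetramethyl-1,3,2-dioxaborolan-2-yl)phenyl]-4-oxo-4H-pyran-2-carboxylate | CCOC(=O)c1cc(=O)cc(-c2ccc(OCc3ccccc3)c(B3OC(C)(C)C(C)(C)O3)c2)o1 | intermediate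
11 | ethyl 6-{4-(benzyloxy)-3-[5,7-bis(benzyloxy)-2-(4-(benzyloxy)phenyl)-4-oxo-4H-chromen-8-yl]phenyl}-4-oxo-4H-pyran-2-carboxylate | CCOC(=O)c1cc(=O)cc(-c2ccc(OCc3ccccc3)c(-c3c(OCc4ccccc4)cc(OCc4ccccc4)c4c(=O)cc(-c5ccc(OCc6ccccc6)cc5)oc34)c2)o1 | intermediate
12 | 6-{4-(benzyloxy)-3-[5,7-bis(benzyloxy)-2-(4-(benzyloxy)phenyl)-4-oxo-4H-chromen-8-yl]phenyl}-4-oxo-4H-pyran-2-carboxylic acid | OC(=O)c1cc(=O)cc(-c2ccc(OCc3ccccc3)c(-c3c(OCc4ccccc4)cc(OCc4ccccc4)c4c(=O)cc(-c5ccc(OCc6ccccc6)cc5)oc34)c2)o1 | intermediate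
13 | acid chloride of 12 (not isolated) | ClC(=O)c1cc(=O)cc(-c2ccc(OCc3ccccc3)c(-c3c(OCc4ccccc4)cc(OCc4ccccc4)c4c(=O)cc(-c5ccc(OCc6ccccc6)cc5)oc34)c2)o1 | intermediate
14 | 2-diazo-1-(6-{4-(benzyloxy)-3-[5,7-bis(benzyloxy)-2-(4-(benzyloxy)phenyl)-4-oxo-4H-chromen-8-yl]phenyl}-4-oxo-4H-pyran-2-yl)ethan-1-one | [N-]=[N+]=CC(=O)c1cc(=O)cc(-c2ccc(OCc3ccccc3)c(-c3c(OCc4ccccc4)cc(OCc4ccccc4)c4c(=O)cc(-c5ccc(OCc6ccccc6)cc5)oc34)c2)o1 | intermediate
15 | 2-chloro-1,1-dimethoxyethane | COC(CCl)OC | starting material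
16 | sodium methoxyacetylide (not isolated) | [Na+].[C-]#COC | intermediate
17 | 1-methoxypropyne | CC#COC | intermediate
18 | pyranylketene, 2-(6-aryl-4-oxo-4H-pyran-2-yl)ethen-1-one with aryl as in 14 (not isolated) | O=C=Cc1cc(=O)cc(-c2ccc(OCc3ccccc3)c(-c3c(OCc4ccccc4)cc(OCc4ccccc4)c4c(=O)cc(-c5ccc(OCc6ccccc6)cc5)oc34)c2)o1 | intermediate
19 | racemic 3-methoxy-2-methyl-4-(6-aryl-4-oxo-4H-pyran-2-yl)cyclobut-2-en-1-one with aryl as in 14 (not isolated) | COC1=C(C)C(=O)C1c1cc(=O)cc(-c2ccc(OCc3ccccc3)c(-c3c(OCc4ccccc4)cc(OCc4ccccc4)c4c(=O)cc(-c5ccc(OCc6ccccc6)cc5)oc34)c2)o1 | intermediate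
20 | (3E)-3-methoxy-2-methyl-4-(6-aryl-4-oxo-4H-pyran-2-yl)buta-1,3-dien-1-one with aryl as in 14, pyranyl cis to the ketene carbon (not isolated) | O=C=C(C)/C(OC)=C\c1cc(=O)cc(-c2ccc(OCc3ccccc3)c(-c3c(OCc4ccccc4)cc(OCc4ccccc4)c4c(=O)cc(-c5ccc(OCc6ccccc6)cc5)oc34)c2)o1 | intermediate
21 | 2-{4-(benzyloxy)-3-[5,7-bis(benzyloxy)-2-(4-(benzyloxy)phenyl)-4-oxo-4H-chromen-8-yl]phenyl}-5-hydroxy-7-methoxy-6-methyl-4H-chromen-4-one | COc1cc2oc(-c3ccc(OCc4ccccc4)c(-c4c(OCc5ccccc5)cc(OCc5ccccc5)c5c(=O)cc(-c6ccc(OCc7ccccc7)cc6)oc45)c3)cc(=O)c2c(O)c1C | intermediate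
22 | 8-[2-hydroxy-5-(5-hydroxy-7-methoxy-6-methyl-4-oxo-4H-chromen-2-yl)phenyl]-5,7-dihydroxy-2-(4-hydroxyphenyl)-4H-chromen-4-one (CNP0113589.0) | COc1cc2oc(-c3ccc(O)c(-c4c(O)cc(O)c5c(=O)cc(-c6ccc(O)cc6)oc45)c3)cc(=O)c2c(O)c1C | target

Total step count: 12. Longest linear sequence: 9 steps (steps 3, 4, 5, 6, 7, 8, 9, 11, 12).

Steps most likely to fail

Step 11 (Proposed new method). The ketene may be intercepted before cycloaddition (dimerisation, acylation of the product phenol). The cyclobutenone may also open mainly by outward rotation, so that closure onto the pyranone stalls. The fallback uses known chemistry, sets out from iodide 3 and returns at 21, with ring A of unit 1 bought ready-made and its methyl group added afterwards.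
- Purchased 1-(2,6-dihydroxy-4-methoxyphenyl)ethanone and 4-(benzyloxy)-3-bromobenzaldehyde are condensed (KOH, EtOH, Claisen–Schmidt) to (E)-3-[4-(benzyloxy)-3-bromophenyl]-1-(2,6-dihydroxy-4-methoxyphenyl)prop-2-en-1-one F1.
- Oxidative cyclisation (I2 cat., DMSO, 120 °C) should give 2-[4-(benzyloxy)-3-bromophenyl]-5-hydroxy-7-methoxy-4H-chromen-4-one F2.
- Iodination ortho to the chelated hydroxyl (BnMe3N ICl2, CaCO3, CH2Cl2/MeOH) should give 2-[4-(benzyloxy)-3-bromophenyl]-5-hydroxy-6-iodo-7-methoxy-4H-chromen-4-one F3.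
- Suzuki methylation at the more reactive C–I bond (trimethylboroxine, Pd(PPh3)4, K2CO3, dioxane, 80 °C) should give 2-[4-(benzyloxy)-3-bromophenyl]-5-hydroxy-7-methoxy-6-methyl-4H-chromen-4-one F4.
- Miyaura borylation (B2pin2, PdCl2(dppf), KOAc) should give 2-[4-(benzyloxy)-3-(4,4,5,5-tetramethyl-1,3,2-dioxaborolan-2-yl)phenyl]-5-hydroxy-7-methoxy-6-methyl-4H-chromen-4-one F5.
- Suzuki coupling of this boronate with 3 under the conditions of step 7 should give 21.

Step 9. Diazomethane may add as a 1,3-dipole to the acyl-activated pyranone C=C, or HCl capture may divert the product to a chloromethyl ketone. The fallback sets out from acid 12 (through acid chloride 13, made as in step 9) and returns at 14, installing the diazo group by diazo transfer instead of acylation.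
- Stille acylation of 13 (Me4Sn, PdCl2(PPh3)2 cat., toluene, 80 °C) should give 2-acetyl-6-{4-(benzyloxy)-3-[5,7-bis(benzyloxy)-2-(4-(benzyloxy)phenyl)-4-oxo-4H-chromen-8-yl]phenyl}-4H-pyran-4-one F6, whose acetyl group holds the only enolisable protons.
- LiN(SiMe3)2 and CF3CO2CH2CF3 (THF, −78 °C) should give the trifluoroacetylated diketone 4,4,4-trifluoro-1-(6-aryl-4-oxo-4H-pyran-2-yl)butane-1,3-dione F7 (not isolated).
- Detrifluoroacetylative diazo transfer (MsN3, Et3N, H2O, MeCN) should then give 14.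

Step 7. Transmetalation at the tri-ortho-substituted biaryl may be slow, with competing protodeboronation and base attack on the pyranone ester. The fallback sets out from bromide 5 and iodide 3 and returns at 11, moving the coupling ahead of the pyranone construction.
- Miyaura borylation of 5 should give 1-[4-(benzyloxy)-3-(4,4,5,5-tetramethyl-1,3,2-dioxaborolan-2-yl)phenyl]ethanone F8.
- Its coupling with 3 (Pd(OAc)2, SPhos, K3PO4, toluene/H2O, 90 °C; a plain ketone tolerates aqueous base) should give the biaryl methyl ketone 8-[5-acetyl-2-(benzyloxy)phenyl]-5,7-bis(benzyloxy)-2-[4-(benzyloxy)phenyl]-4H-chromen-4-one F9.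
- Claisen condensation with EtOAc (NaH, THF) should give the biaryl butane-1,3-dione F10.
- Oxalylation with 7 (NaOEt, EtOH) through the biaryl trioxohexanoate F11 (not isolated) and acid closure should give 11. The flavone of unit 2 must then survive alkoxide, which is why this order is held in reserve.

Further compounds
F1 | step 11 | (E)-3-[4-(benzyloxy)-3-bromophenyl]-1-(2,6-dihydroxy-4-methoxyphenyl)prop-2-en-1-one | COc1cc(O)c(C(=O)/C=C/c2ccc(OCc3ccccc3)c(Br)c2)c(O)c1
F2 | step 11 | 2-[4-(benzyloxy)-3-bromophenyl]-5-hydroxy-7-methoxy-4H-chromen-4-one | COc1cc(O)c2c(=O)cc(-c3ccc(OCc4ccccc4)c(Br)c3)oc2c1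
F3 | step 11 | 2-[4-(benzyloxy)-3-bromophenyl]-5-hydroxy-6-iodo-7-methoxy-4H-chromen-4-one | COc1cc2oc(-c3ccc(OCc4ccccc4)c(Br)c3)cc(=O)c2c(O)c1I
F4 | step 11 | 2-[4-(benzyloxy)-3-bromophenyl]-5-hydroxy-7-methoxy-6-methyl-4H-chromen-4-one | COc1cc2oc(-c3ccc(OCc4ccccc4)c(Br)c3)cc(=O)c2c(O)c1C
F5 | step 11 | 2-[4-(benzyloxy)-3-(4,4,5,5-tetramethyl-1,3,2-dioxaborolan-2-yl)phenyl]-5-hydroxy-7-methoxy-6-methyl-4H-chromen-4-one | COc1cc2oc(-c3ccc(OCc4ccccc4)c(B4OC(C)(C)C(C)(C)O4)c3)cc(=O)c2c(O)c1C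
F6 | step 9 | 2-acetyl-6-{4-(benzyloxy)-3-[5,7-bis(benzyloxy)-2-(4-(benzyloxy)phenyl)-4-oxo-4H-chromen-8-yl]phenyl}-4H-pyran-4-one | CC(=O)c1cc(=O)cc(-c2ccc(OCc3ccccc3)c(-c3c(OCc4ccccc4)cc(OCc4ccccc4)c4c(=O)cc(-c5ccc(OCc6ccccc6)cc5)oc34)c2)o1
F7 | step 9 | 4,4,4-trifluoro-1-(6-{4-(benzyloxy)-3-[5,7-bis(benzyloxy)-2-(4-(benzyloxy)phenyl)-4-oxo-4H-chromen-8-yl]phenyl}-4-oxo-4H-pyran-2-yl)butane-1,3-dione | O=C(CC(=O)c1cc(=O)cc(-c2ccc(OCc3ccccc3)c(-c3c(OCc4ccccc4)cc(OCc4ccccc4)c4c(=O)cc(-c5ccc(OCc6ccccc6)cc5)oc34)c2)o1)C(F)(F)F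
F8 | step 7 | 1-[4-(benzyloxy)-3-(4,4,5,5-tetramethyl-1,3,2-dioxaborolan-2-yl)phenyl]ethanone | CC(=O)c1ccc(OCc2ccccc2)c(B2OC(C)(C)C(C)(C)O2)c1
F9 | step 7 | 8-[5-acetyl-2-(benzyloxy)phenyl]-5,7-bis(benzyloxy)-2-[4-(benzyloxy)phenyl]-4H-chromen-4-one | CC(=O)c1ccc(OCc2ccccc2)c(-c2c(OCc3ccccc3)cc(OCc3ccccc3)c3c(=O)cc(-c4ccc(OCc5ccccc5)cc4)oc23)c1
F10 | step 7 | 1-{4-(benzyloxy)-3-[5,7-bis(benzyloxy)-2-(4-(benzyloxy)phenyl)-4-oxo-4H-chromen-8-yl]phenyl}butane-1,3-dione | CC(=O)CC(=O)c1ccc(OCc2ccccc2)c(-c2c(OCc3ccccc3)cc(OCc3ccccc3)c3c(=O)cc(-c4ccc(OCc5ccccc5)cc4)oc23)c1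
F11 | step 7 | ethyl 6-{4-(benzyloxy)-3-[5,7-bis(benzyloxy)-2-(4-(benzyloxy)phenyl)-4-oxo-4H-chromen-8-yl]phenyl}-2,4,6-trioxohexanoate | CCOC(=O)C(=O)CC(=O)CC(=O)c1ccc(OCc2ccccc2)c(-c2c(OCc3ccccc3)cc(OCc3ccccc3)c3c(=O)cc(-c4ccc(OCc5ccccc5)cc4)oc23)c1
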